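## The problem

Target 23 is a tetrahydrofuran (O1, C2–C5) in which C2 carries a 3,4-dimethoxyphenyl group, C3 a CH2O arm esterified with 3,4-dimethoxybenzoic acid, C4 a free secondary hydroxyl, and C5 is an unsubstituted CH2. The three stereocentres are contiguous, (2S,3R,4S), with all three substituents on one face of the ring. This is the most crowded arrangement, so it cannot be reached by equilibration and each centre has to be set kinetically. C2 and C3 can be made together as an acyclic syn pair, which becomes cis once the ring is closed; the cis pair can then direct the introduction of the C4 hydroxyl from a planar carbonyl. The C2–O1 bond is a cyclic 3,4-dimethoxybenzyl ether, which is ionized by strong Lewis or Brønsted acids, attacked by quinone oxidants and open to hydrogenolysis, so late deprotections must avoid all three. The ester must sit on the primary oxygen beside a free cis hydroxyl, which calls for a late, selective acylation; and any intermediate with a carbonyl at C4 has an acidic hydrogen at C3 and a β-oxygen on the exocyclic carbon, so it will epimerize or eliminate with base. The enabling feature is C5: a bare methylene between O1 and C4 is what a diazomethyl ketone leaves behind when its carbenoid inserts into the C2 hydroxyl, forming O1–C5 and leaving C4 as a ketone with one open face.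

## Retrosynthesis

**Ester C–O bond and the label on the primary oxygen.** Target 23 is cut at the ester, giving diol 21 and acid chloride 22. The ester cannot be carried earlier: it would sit β to the C4 ketone (elimination) and would meet a hydride reagent. The forward step only asks that the primary hydroxyl of 21 reacts before the hindered secondary one. Diol 21 comes from silyl ether 20 by fluoride. A benzyl ether would be the cheaper label, but its removal needs a Lewis acid, hydrogenolysis or an oxidant, each of which endangers the dimethoxybenzylic C2–O1 bond. A benzyloxy oxygen could also capture the carbenoid of the key step and undergo a Stevens shift. A triisopropylsilyl ether avoids both problems.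

**C4–H bond.** Alcohol 20 is traced to ketone 19. This removes one stereocentre and replaces it with a planar carbon whose two faces are differentiated by the cis substituents at C3 and C2. Bringing the C4 configuration in from a separate chiral building block would be longer. The forward step needs a hydride large enough to respect the shielded face and cold enough not to enolize C3.

**O1–C5 bond (key disconnection).** Ketone 19 is opened to the hydroxy diazoketone 18. Closing O1–C2 instead would mean substitution at a benzylic carbon that ionizes easily, which would put the C2 configuration at risk. A C–C closure would have to create stereocentres in the ring-forming step. Cutting O1–C5 breaks a bond to a carbon without stereochemistry and can be re-formed under neutral conditions. The precursor is acyclic and carries only the two centres of an aldol. The forward reaction must choose the hydroxyl over the electron-rich arene and over the silyl ether oxygen, and must not epimerize the centre α to the new ketone.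

**C4–C5 bond.** Diazoketone 18 comes from its triethylsilyl ether 17, and 17 from carboxylic acid 14 and diazomethane 15. Acylation of diazomethane makes the C–C bond without touching the α-centre. The temporary silyl group keeps the benzylic hydroxyl out of the activation step and blocks retro-aldol cleavage. The forward sequence asks for removal of that triethylsilyl group in the presence of the primary triisopropylsilyl ether and the diazo group.

**C2–C3 bond.** Acid 14 is derived from imide 12, and 12 from aldol adduct 11. Adduct 11 is cut between the two stereocentres into imide 7 and aldehyde 8. An auxiliary-controlled boron aldol sets both centres in one step, syn and in the required absolute sense, with the (S)-auxiliary. No later step needs to correct either centre. The forward step needs a clean (Z)-enolate and no loss of the β-silyloxy group.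

**N-acyl bond and the three-carbon unit.** Imide 7 is assembled from acid 4 and oxazolidinone 5. Acid 4 comes from alcohol 2, which is the monosilyl ether of diol 1. These are routine operations on cheap materials; they are the price of using a silyl ether in place of a purchasable benzyloxy acid.

## Roads not taken

**Alternative 1:** The ring is cut at O1–C2 and the exocyclic carbon is cut from C3. The precursor would be (2S)-2-(tert-butyldimethylsilyloxy)-4-(3,4-dimethoxyphenyl)but-3-yn-1-ol A2, whose single stereocentre is the future C4. With PdI2/KI under CO and air in methanol, the primary hydroxyl of A2 would add to the palladium-bound alkyne (5-endo-dig, O1–C2). The vinylpalladium species would then take up CO and methanol, giving methyl (4S)-4-(tert-butyldimethylsilyloxy)-2-(3,4-dimethoxyphenyl)-4,5-dihydrofuran-3-carboxylate A1. Hydrogenation anti to the silyloxy group, ester reduction, acylation and desilylation would follow.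

- Merits: ring and side-chain carbon are installed in one catalytic operation, only the one stereocentre of A2 has to be sourced, and no diazo compound or stoichiometric auxiliary is needed.
- Weak points: A1 is a 4-oxygenated 4,5-dihydrofuran, one elimination away from an aromatic furan. The warm, acid-generating conditions of oxidative carbonylation favour that loss of silanol, which would erase the only stereocentre. If A1 survives, C2 and C3 must both come from hydrogenation of a tetrasubstituted push–pull alkene on the face opposite the C4 substituent. Such alkenes are sluggish, and once saturated the C2–O1 bond becomes a dimethoxybenzylic ether that the same catalyst can cleave.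
- Comparison: in catalyst economy and hazard this road is better, and its length is comparable. The chosen plan sets against it stereocentres installed by reactions with firm models (auxiliary aldol for C2/C3, hindered hydride for C4) and no intermediate that can aromatize.

**Alternative 2:** The cut is the C3–CH2 bond together with the C2–H bond. The substrate would be (3S)-3-[(bromomethyl)dimethylsilyloxy]-5-(3,4-dimethoxyphenyl)-2,3-dihydrofuran A4. Bu3SnH would generate the silylmethyl radical, which closes 5-exo onto the enol ether carbon that becomes C3. The benzylic, oxygen-stabilized radical at C2 would then take hydrogen on the convex face of the new cis-fused bicycle, giving the cis-fused bicyclic siloxane A3. Tamao oxidation of the C–Si bond would deliver diol 21 of the present route directly.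

- Merits: the tether makes the C3/C4 cis relationship unavoidable, the conditions are neutral, and the sequence after the key step is one step shorter than here.
- Weak points: A4 is a 3-oxygenated 2,3-dihydrofuran with an electron-rich aryl enol ether. It aromatizes by loss of the C3 oxygen substituent with traces of acid, and it must first be made enantiopure. The radical adds to an electron-rich alkene, so premature reduction competes. The C2 centre depends on hydrogen transfer to a planar, long-lived benzylic radical, and convex-face delivery has to place the aryl group on the concave face, the more hindered outcome. Stoichiometric tin is a further cost.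
- Comparison: this is the better plan for the C3/C4 relationship, and it meets the same final acylation problem. The chosen plan sets against it a C2 centre fixed by an aldol and stable acyclic intermediates up to ring closure.

**Alternative 3:** The cut is the C2–C3 bond, made by ring contraction. The sugar D-arabinose A7 would be converted into the C-(3,4-dimethoxyphenyl) pyranoside triflate A6, which has a free 2-hydroxyl, an equatorial 3-O-triflate and a 4-O-benzoate. On ionization of the triflate, the ring bond from sugar C1 to sugar C2, antiperiplanar to the leaving group, would migrate to sugar C3 with inversion. The 2-hydroxyl carbon would collapse to a formyl group, giving the all-cis 4-benzoyloxy-2-(3,4-dimethoxyphenyl)tetrahydrofuran-3-carbaldehyde A5. Aldehyde reduction, ester exchange and acylation would finish.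

- Merits: all three stereocentres come from the cheap sugar A7 by a stereospecific shift, with no auxiliary, no asymmetric reagent and no diazo chemistry. In this respect the road is better than the chosen one.
- Weak points: reaching A6 needs a stereocontrolled C-arylation at the anomeric carbon and differentiation of three secondary hydroxyls, which costs more steps than the whole front end of the chosen route. The neighbouring benzoate and the ring oxygen can intercept the developing cation in place of the migrating bond. A5 is an all-cis aldehyde with an acidic C3 hydrogen and a β-benzoate, set up for epimerization and elimination. The end game must also exchange a secondary benzoate for a primary dimethoxybenzoate.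
- Comparison: the chosen plan gives up the chiral-pool advantage for a recoverable auxiliary. It sets against that a shorter protecting-group sequence and a ketone (19) that is reduced at once, in place of an epimerizable aldehyde that must be carried.

Key step: step 9

Remark: the rhodium carbenoid and oxonium ylide of step 9 are catalyst-bound transients and carry no number, whereas species that persist until the next reagent is added (mixed anhydrides, boron enolate and aldolate, peroxy acid) are numbered; diazomethane 15 is counted as a starting material, distilled as an ethereal solution from commercial N-methyl-N-nitroso-p-toluenesulfonamide and KOH just before use.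

## Route

Step 1
Reactants: 1 propane-1,3-diol
Product: 2 3-(triisopropylsilyloxy)propan-1-ol
Conditions: TIPSCl (1 equiv), imidazole, 1 (5 equiv), DMF, 0 °C to rt
Reagents that add atoms: chlorotriisopropylsilane, CC(C)[Si](Cl)(C(C)C)C(C)C
Why: Statistical monosilylation (silyl ether formation) of a symmetrical diol; the excess of the cheap, water-soluble diol suppresses the bis-silyl ether and is washed out. The bulky silyl group is chosen because it must later shield this oxygen from the carbenoid and outlast a triethylsilyl ether under fluoride.

Step 2
Reactants: 2 3-(triisopropylsilyloxy)propan-1-ol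
Product: 4 3-(triisopropylsilyloxy)propanoic acid, via 3-(triisopropylsilyloxy)propanal 3 (not isolated)
Conditions: TEMPO (cat.), PhI(OAc)2, MeCN/H2O (1:1), rt
Reagents that add atoms: water, O
Why: TEMPO/PhI(OAc)2 oxidation in aqueous acetonitrile takes a primary alcohol through the aldehyde and its hydrate to the carboxylic acid under near-neutral conditions that leave the silyl ether intact.

Step 3
Reactants: 4 3-(triisopropylsilyloxy)propanoic acid, 5 (S)-4-benzyloxazolidin-2-one
Product: 7 (S)-4-benzyl-3-[3-(triisopropylsilyloxy)propanoyl]oxazolidin-2-one, via mixed pivalic anhydride 6 (not isolated)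
Conditions: t-BuCOCl, Et3N, THF, −20 °C; then LiCl, 5, −20 °C to rt
Reagents that add atoms: none
Why: N-Acylation of the oxazolidinone through a mixed pivalic anhydride (LiCl/Et3N variant); the nucleophile attacks the less hindered, non-pivaloyl carbonyl, and no strong base is present that could eliminate the β-silyloxy group.

Step 4
Reactants: 7 (S)-4-benzyl-3-[3-(triisopropylsilyloxy)propanoyl]oxazolidin-2-one, 8 3,4-dimethoxybenzaldehyde
Product: 11 (S)-4-benzyl-3-[(2S,3S)-3-(3,4-dimethoxyphenyl)-3-hydroxy-2-(triisopropylsilyloxymethyl)propanoyl]oxazolidin-2-one, via dibutylboron (Z)-enolate 9 (not isolated), via dibutylboron aldolate 10 (not isolated)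
Conditions: Bu2BOTf, i-Pr2NEt, CH2Cl2, −78 to 0 °C; 8, −78 to 0 °C; then pH 7 buffer, MeOH, H2O2, 0 °C
Reagents that add atoms: none
Why: Evans syn-aldol reaction: soft enolization gives the (Z)-boron enolate, which adds to the aldehyde through a chair-like Zimmerman–Traxler transition state on the enolate face away from the benzyl group of the auxiliary. Both new stereocentres, (2S,3S), are set here under auxiliary control; their syn relationship is the later cis relationship of C2 and C3 of the ring. The covalent boron enolate does not expel the poor silyloxide leaving group at low temperature.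

Step 5
Reactants: 11 (S)-4-benzyl-3-[(2S,3S)-3-(3,4-dimethoxyphenyl)-3-hydroxy-2-(triisopropylsilyloxymethyl)propanoyl]oxazolidin-2-one
Product: 12 (S)-4-benzyl-3-[(2S,3S)-3-(3,4-dimethoxyphenyl)-3-(triethylsilyloxy)-2-(triisopropylsilyloxymethyl)propanoyl]oxazolidin-2-one
Conditions: TESOTf, 2,6-lutidine, CH2Cl2, −78 °C
Reagents that add atoms: triethylsilyl trifluoromethanesulfonate, CC[Si](CC)(CC)OS(=O)(=O)C(F)(F)F
Why: O-Silylation with a silyl triflate and a hindered base; capping the benzylic aldol hydroxyl blocks retro-aldol cleavage during the basic hydrolysis and keeps the hydroxyl out of the mixed-anhydride step.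

Step 6
Reactants: 12 (S)-4-benzyl-3-[(2S,3S)-3-(3,4-dimethoxyphenyl)-3-(triethylsilyloxy)-2-(triisopropylsilyloxymethyl)propanoyl]oxazolidin-2-one
Product: 14 (2S,3S)-3-(3,4-dimethoxyphenyl)-3-(triethylsilyloxy)-2-(triisopropylsilyloxymethyl)propanoic acid, via peroxy acid 13 (not isolated)
Conditions: LiOH, H2O2, THF/H2O (3:1), 0 °C; aq Na2SO3; aq HCl to pH 4, 0 °C
Reagents that add atoms: hydrogen peroxide, OO
Why: Hydroperoxide cleavage of the N-acyl oxazolidinone: the hydroperoxide anion attacks the exocyclic carbonyl selectively even in hindered imides, sulfite reduces the peroxy acid, and the auxiliary is recovered. The α-centre is not enolized at 0 °C and both silyl ethers tolerate the brief, mildly acidic work-up.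

Step 7
Reactants: 14 (2S,3S)-3-(3,4-dimethoxyphenyl)-3-(triethylsilyloxy)-2-(triisopropylsilyloxymethyl)propanoic acid, 15 diazomethane
Product: 17 (3S,4S)-1-diazo-4-(3,4-dimethoxyphenyl)-4-(triethylsilyloxy)-3-(triisopropylsilyloxymethyl)butan-2-one, via isobutyl carbonic mixed anhydride 16 (not isolated)
Conditions: i-BuOCOCl, N-methylmorpholine, THF, −20 °C; then 15, Et2O, −20 to 0 °C
Reagents that add atoms: none
Why: Acylation of diazomethane by a mixed carbonic anhydride (first stage of the Arndt–Eistert sequence): diazomethane attacks the acyl carbonyl and the acyl diazonium loses a proton to give the diazomethyl ketone. Activation under a weak base leaves the α-stereocentre untouched.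

Step 8
Reactants: 17 (3S,4S)-1-diazo-4-(3,4-dimethoxyphenyl)-4-(triethylsilyloxy)-3-(triisopropylsilyloxymethyl)butan-2-one
Product: 18 (3S,4S)-1-diazo-4-(3,4-dimethoxyphenyl)-4-hydroxy-3-(triisopropylsilyloxymethyl)butan-2-one
Conditions: TBAF, AcOH (1:1), THF, 0 °C
Reagents that add atoms: none
Why: Buffered fluoride desilylation: the triethylsilyl ether is far more labile toward fluoride than the primary triisopropylsilyl ether. The acetic acid buffer keeps the medium near neutral, so the diazo group is not protonated and the β-hydroxy ketone never sees free alkoxide (no retro-aldol, no epimerization).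

Step 9
Reactants: 18 (3S,4S)-1-diazo-4-(3,4-dimethoxyphenyl)-4-hydroxy-3-(triisopropylsilyloxymethyl)butan-2-one
Product: 19 (4S,5S)-5-(3,4-dimethoxyphenyl)-4-(triisopropylsilyloxymethyl)dihydrofuran-3(2H)-one
Conditions: Rh2(OAc)4 (1 mol %), CH2Cl2 (high dilution), rt, slow addition of 18
Reagents that add atoms: none
Why: Rh2(OAc)4 decomposes the terminal diazoketone with loss of N2 to an electrophilic rhodium carbenoid at the former diazo carbon. The benzylic hydroxyl oxygen, four atoms away, adds to this carbon to give a five-membered cyclic oxonium ylide, and a fast proton shift from oxygen to carbon releases the catalyst and the ketone; this forms the O1–C5 bond. The closest known reaction type is the Rh2(OAc)4-catalysed intramolecular O–H insertion of hydroxy α-diazoketones to tetrahydrofuran-3-ones. The ring closes in a five-membered mode in which the attacked carbenoid carbon becomes a ring atom and the Rh=C bond lies outside the ring (formally 5-exo). No stereocentre is created: the two centres from the aldol are carried through unchanged and their syn relationship becomes cis on the ring. The step needs chemoselectivity against addition of the carbenoid to the electron-rich arene (a six-membered, Buchner-type path) and against ylide formation at the other γ-oxygen. The free hydroxyl is the most nucleophilic and least hindered donor, and the second oxygen is buried under a triisopropylsilyl group, where a benzyl ether could instead undergo a Stevens [1,2]-shift. Neutral, aprotic conditions at room temperature and slow addition protect the epimerizable centre α to the new ketone and suppress carbene dimerization and intermolecular insertion.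

Step 10
Reactants: 19 (4S,5S)-5-(3,4-dimethoxyphenyl)-4-(triisopropylsilyloxymethyl)dihydrofuran-3(2H)-one
Product: 20 (3S,4R,5S)-5-(3,4-dimethoxyphenyl)-4-(triisopropylsilyloxymethyl)tetrahydrofuran-3-ol
Conditions: LiBH(s-Bu)3, THF, −78 °C; then aq NaOH, H2O2, 0 °C
Reagents that add atoms: none
Why: Diastereoselective ketone reduction with a bulky trialkylborohydride: hydride approaches the carbonyl from the face opposite the adjacent silyloxymethyl group and the cis aryl group, so the new hydroxyl ends up cis to both (3S, all-cis). The low temperature avoids enolization of the α-centre.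

Step 11
Reactants: 20 (3S,4R,5S)-5-(3,4-dimethoxyphenyl)-4-(triisopropylsilyloxymethyl)tetrahydrofuran-3-ol
Product: 21 (3S,4R,5S)-5-(3,4-dimethoxyphenyl)-4-(hydroxymethyl)tetrahydrofuran-3-ol
Conditions: TBAF, THF, 0 °C to rt
Reagents that add atoms: none
Why: Fluoride cleavage of the primary silyl ether (desilylation); the conditions are neither acidic, oxidizing nor reducing, so the dimethoxybenzylic C–O bond of the ring is not at risk.

Step 12
Reactants: 21 (3S,4R,5S)-5-(3,4-dimethoxyphenyl)-4-(hydroxymethyl)tetrahydrofuran-3-ol, 22 3,4-dimethoxybenzoyl chloride
Product: 23 [(2S,3R,4S)-2-(3,4-dimethoxyphenyl)-4-hydroxytetrahydrofuran-3-yl]methyl 3,4-dimethoxybenzoate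
Conditions: 22 (1.05 equiv), 2,4,6-collidine, CH2Cl2, −40 to 0 °C
Reagents that add atoms: none
Why: Chemoselective O-acylation (esterification with an acid chloride and a hindered pyridine base): the primary hydroxyl reacts much faster than the secondary ring hydroxyl, which is flanked by the cis side chain. The moderate electrophilicity of the electron-rich aroyl chloride and the low temperature sharpen this preference.

## Compound list

1 | propane-1,3-diol | OCCCO | starting material
2 | 3-(triisopropylsilyloxy)propan-1-ol | CC(C)[Si](OCCCO)(C(C)C)C(C)C | intermediate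
3 | 3-(triisopropylsilyloxy)propanal | CC(C)[Si](OCCC=O)(C(C)C)C(C)C | intermediate
4 | 3-(triisopropylsilyloxy)propanoic acid | CC(C)[Si](OCCC(=O)O)(C(C)C)C(C)C | intermediate
5 | (S)-4-benzyloxazolidin-2-one | O=C1N[C@@H](Cc2ccccc2)CO1 | starting material
6 | pivalic 3-(triisopropylsilyloxy)propanoic anhydride (mixed pivalic anhydride) | CC(C)[Si](OCCC(=O)OC(=O)C(C)(C)C)(C(C)C)C(C)C | intermediate
7 | (S)-4-benzyl-3-[3-(triisopropylsilyloxy)propanoyl]oxazolidin-2-one | CC(C)[Si](OCCC(=O)N1[C@@H](Cc2ccccc2)COC1=O)(C(C)C)C(C)C | intermediate
8 | 3,4-dimethoxybenzaldehyde (veratraldehyde) | COc1ccc(C=O)cc1OC | starting material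
9 | dibutylboron (Z)-enolate of 7 | CCCCB(CCCC)O/C(=C\CO[Si](C(C)C)(C(C)C)C(C)C)N1[C@@H](Cc2ccccc2)COC1=O | intermediate
10 | dibutylboron aldolate (O-dibutylboryl derivative of 11) | O=C1OC[C@H](Cc2ccccc2)N1C(=O)[C@@H](CO[Si](C(C)C)(C(C)C)C(C)C)[C@H](OB(CCCC)CCCC)c3ccc(OC)c(OC)c3 | intermediate
11 | (S)-4-benzyl-3-[(2S,3S)-3-(3,4-dimethoxyphenyl)-3-hydroxy-2-(triisopropylsilyloxymethyl)propanoyl]oxazolidin-2-one | O=C1OC[C@H](Cc2ccccc2)N1C(=O)[C@@H](CO[Si](C(C)C)(C(C)C)C(C)C)[C@H](O)c3ccc(OC)c(OC)c3 | intermediate
12 | (S)-4-benzyl-3-[(2S,3S)-3-(3,4-dimethoxyphenyl)-3-(triethylsilyloxy)-2-(triisopropylsilyloxymethyl)propanoyl]oxazolidin-2-one | O=C1OC[C@H](Cc2ccccc2)N1C(=O)[C@@H](CO[Si](C(C)C)(C(C)C)C(C)C)[C@H](O[Si](CC)(CC)CC)c3ccc(OC)c(OC)c3 | intermediate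
13 | (2S,3S)-3-(3,4-dimethoxyphenyl)-3-(triethylsilyloxy)-2-(triisopropylsilyloxymethyl)propaneperoxoic acid | OOC(=O)[C@@H](CO[Si](C(C)C)(C(C)C)C(C)C)[C@H](O[Si](CC)(CC)CC)c1ccc(OC)c(OC)c1 | intermediate
14 | (2S,3S)-3-(3,4-dimethoxyphenyl)-3-(triethylsilyloxy)-2-(triisopropylsilyloxymethyl)propanoic acid | OC(=O)[C@@H](CO[Si](C(C)C)(C(C)C)C(C)C)[C@H](O[Si](CC)(CC)CC)c1ccc(OC)c(OC)c1 | intermediate
15 | diazomethane | C=[N+]=[N-] | starting material
16 | isobutyl carbonic mixed anhydride of 14 | CC(C)COC(=O)OC(=O)[C@@H](CO[Si](C(C)C)(C(C)C)C(C)C)[C@H](O[Si](CC)(CC)CC)c1ccc(OC)c(OC)c1 | intermediate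
17 | (3S,4S)-1-diazo-4-(3,4-dimethoxyphenyl)-4-(triethylsilyloxy)-3-(triisopropylsilyloxymethyl)butan-2-one | [N-]=[N+]=CC(=O)[C@@H](CO[Si](C(C)C)(C(C)C)C(C)C)[C@H](O[Si](CC)(CC)CC)c1ccc(OC)c(OC)c1 | intermediate
18 | (3S,4S)-1-diazo-4-(3,4-dimethoxyphenyl)-4-hydroxy-3-(triisopropylsilyloxymethyl)butan-2-one | [N-]=[N+]=CC(=O)[C@@H](CO[Si](C(C)C)(C(C)C)C(C)C)[C@H](O)c1ccc(OC)c(OC)c1 | intermediate
19 | (4S,5S)-5-(3,4-dimethoxyphenyl)-4-(triisopropylsilyloxymethyl)dihydrofuran-3(2H)-one (cis) | CC(C)[Si](OC[C@@H]1C(=O)CO[C@@H]1c2ccc(OC)c(OC)c2)(C(C)C)C(C)C | intermediate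
20 | (3S,4R,5S)-5-(3,4-dimethoxyphenyl)-4-(triisopropylsilyloxymethyl)tetrahydrofuran-3-ol (all-cis) | CC(C)[Si](OC[C@@H]1[C@H](O)CO[C@@H]1c2ccc(OC)c(OC)c2)(C(C)C)C(C)C | intermediate
21 | (3S,4R,5S)-5-(3,4-dimethoxyphenyl)-4-(hydroxymethyl)tetrahydrofuran-3-ol (all-cis) | OC[C@@H]1[C@H](O)CO[C@@H]1c2ccc(OC)c(OC)c2 | intermediate
22 | 3,4-dimethoxybenzoyl chloride | COc1ccc(C(Cl)=O)cc1OC | starting material
23 | [(2S,3R,4S)-2-(3,4-dimethoxyphenyl)-4-hydroxytetrahydrofuran-3-yl]methyl 3,4-dimethoxybenzoate | COc1ccc(C(=O)OC[C@@H]2[C@H](O)CO[C@@H]2c2ccc(OC)c(OC)c2)cc1OC | target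

## Step count and least certain steps

Total step count: 12. Longest linear sequence: 12 steps (1 to 23); compounds 5, 8, 15 and 22 enter as reagents along this line.

**Step 9 (key step).** The carbenoid may attack the dimethoxyphenyl ring (Buchner-type addition or aromatic substitution) in competition with O–H insertion. Intermolecular insertion or carbene dimerization may occur if the diazoketone accumulates. The cis ketone may epimerize α to the carbonyl, or lose the β-silyloxy group, during isolation. For this reason the crude ketone should be filtered through a neutral pad and reduced at once.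

Fallback, starting from 18 and rejoining at 19: the ring would be closed by displacement instead of carbenoid chemistry. One equivalent of HBr in Et2O at −30 °C protonates the diazo carbon and bromide displaces N2, giving the bromomethyl ketone (3S,4S)-1-bromo-4-(3,4-dimethoxyphenyl)-4-hydroxy-3-(triisopropylsilyloxymethyl)butan-2-one F1. The acid is consumed by the diazo group before it can ionize the benzylic alcohol. Ag2O in CH2Cl2 then promotes intramolecular 5-exo-tet O-alkylation (Williamson type) of the benzylic hydroxyl to give 19.

**Step 8.** The triisopropylsilyl group may be lost alongside the triethylsilyl group. Fluoride may also trigger retro-aldol cleavage or epimerization of the liberated β-hydroxy ketone if the buffer is insufficient.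

Fallback, starting from 11 and rejoining at 18: the temporary silyl group would be left out. LiOH/H2O2 cleavage of 11 gives, through the peroxy acid (2S,3S)-3-(3,4-dimethoxyphenyl)-3-hydroxy-2-(triisopropylsilyloxymethyl)propaneperoxoic acid F2 and sulfite reduction, the free hydroxy acid (2S,3S)-3-(3,4-dimethoxyphenyl)-3-hydroxy-2-(triisopropylsilyloxymethyl)propanoic acid F3. Isobutyl chloroformate and N-methylmorpholine at −20 °C activate the carboxylate much faster than the hindered secondary hydroxyl, giving the hydroxy acid isobutyl carbonic mixed anhydride F4. Diazomethane 15 then gives 18 directly.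

**Step 10.** Facial selectivity of hydride delivery may be poor, or the basic hydride may enolize the ketone and so epimerize the centre next to it.

Fallback, starting from 19 and rejoining at 20: the ketone would be reduced with NaBH4 in MeOH at −40 °C and the epimers separated. The unwanted epimer (3R,4R,5S)-5-(3,4-dimethoxyphenyl)-4-(triisopropylsilyloxymethyl)tetrahydrofuran-3-ol F5 would be inverted under Mitsunobu conditions (4-nitrobenzoic acid, PPh3, DIAD) to the all-cis ester (3S,4S,5S)-5-(3,4-dimethoxyphenyl)-4-(triisopropylsilyloxymethyl)tetrahydrofuran-3-yl 4-nitrobenzoate F6. Methanolysis with K2CO3 in MeOH gives 20.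

**Step 12.** Acylation may also occur at the secondary hydroxyl, or the acyl group may migrate from the primary to the cis secondary oxygen.

Fallback, starting from 20 and rejoining at 23: selectivity would be enforced by protection. The secondary hydroxyl of 20 is esterified with levulinic acid (DCC, DMAP) to (3S,4S,5S)-5-(3,4-dimethoxyphenyl)-4-(triisopropylsilyloxymethyl)tetrahydrofuran-3-yl 4-oxopentanoate F7. HF·pyridine in THF removes the silyl ether under mildly acidic conditions that do not promote acyl migration, giving (3S,4S,5S)-5-(3,4-dimethoxyphenyl)-4-(hydroxymethyl)tetrahydrofuran-3-yl 4-oxopentanoate F8. Acylation with 22 and pyridine gives [(2S,3S,4S)-2-(3,4-dimethoxyphenyl)-4-(4-oxopentanoyloxy)tetrahydrofuran-3-yl]methyl 3,4-dimethoxybenzoate F9. Hydrazine acetate removes the levulinate selectively and leaves the aryl ester, giving 23.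

## Further compounds

F1 | step 9 | (3S,4S)-1-bromo-4-(3,4-dimethoxyphenyl)-4-hydroxy-3-(triisopropylsilyloxymethyl)butan-2-one | BrCC(=O)[C@@H](CO[Si](C(C)C)(C(C)C)C(C)C)[C@H](O)c1ccc(OC)c(OC)c1
F2 | step 8 | (2S,3S)-3-(3,4-dimethoxyphenyl)-3-hydroxy-2-(triisopropylsilyloxymethyl)propaneperoxoic acid | OOC(=O)[C@@H](CO[Si](C(C)C)(C(C)C)C(C)C)[C@H](O)c1ccc(OC)c(OC)c1
F3 | step 8 | (2S,3S)-3-(3,4-dimethoxyphenyl)-3-hydroxy-2-(triisopropylsilyloxymethyl)propanoic acid | OC(=O)[C@@H](CO[Si](C(C)C)(C(C)C)C(C)C)[C@H](O)c1ccc(OC)c(OC)c1
F4 | step 8 | hydroxy acid isobutyl carbonic mixed anhydride (mixed anhydride of F3) | CC(C)COC(=O)OC(=O)[C@@H](CO[Si](C(C)C)(C(C)C)C(C)C)[C@H](O)c1ccc(OC)c(OC)c1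
F5 | step 10 | (3R,4R,5S)-5-(3,4-dimethoxyphenyl)-4-(triisopropylsilyloxymethyl)tetrahydrofuran-3-ol | CC(C)[Si](OC[C@@H]1[C@@H](O)CO[C@@H]1c2ccc(OC)c(OC)c2)(C(C)C)C(C)C
F6 | step 10 | (3S,4S,5S)-5-(3,4-dimethoxyphenyl)-4-(triisopropylsilyloxymethyl)tetrahydrofuran-3-yl 4-nitrobenzoate | CC(C)[Si](OC[C@@H]1[C@H](OC(=O)c3ccc(cc3)[N+](=O)[O-])CO[C@@H]1c2ccc(OC)c(OC)c2)(C(C)C)C(C)C
F7 | step 12 | (3S,4S,5S)-5-(3,4-dimethoxyphenyl)-4-(triisopropylsilyloxymethyl)tetrahydrofuran-3-yl 4-oxopentanoate | CC(C)[Si](OC[C@@H]1[C@H](OC(=O)CCC(C)=O)CO[C@@H]1c2ccc(OC)c(OC)c2)(C(C)C)C(C)C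
F8 | step 12 | (3S,4S,5S)-5-(3,4-dimethoxyphenyl)-4-(hydroxymethyl)tetrahydrofuran-3-yl 4-oxopentanoate | OC[C@@H]1[C@H](OC(=O)CCC(C)=O)CO[C@@H]1c2ccc(OC)c(OC)c2
F9 | step 12 | [(2S,3S,4S)-2-(3,4-dimethoxyphenyl)-4-(4-oxopentanoyloxy)tetrahydrofuran-3-yl]methyl 3,4-dimethoxybenzoate | COc1ccc(C(=O)OC[C@@H]2[C@H](OC(=O)CCC(C)=O)CO[C@@H]2c2ccc(OC)c(OC)c2)cc1OC
A1 | alternative 1 | methyl (4S)-4-(tert-butyldimethylsilyloxy)-2-(3,4-dimethoxyphenyl)-4,5-dihydrofuran-3-carboxylate | COC(=O)C1=C(c2ccc(OC)c(OC)c2)OC[C@H]1O[Si](C)(C)C(C)(C)C
A2 | alternative 1 | (2S)-2-(tert-butyldimethylsilyloxy)-4-(3,4-dimethoxyphenyl)but-3-yn-1-ol | OC[C@@H](O[Si](C)(C)C(C)(C)C)C#Cc1ccc(OC)c(OC)c1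
A3 | alternative 2 | cis-fused bicyclic siloxane (dimethylsilyl bridge from the C4 oxygen to the C3 methylene, aryl cis to the CH2 arm) | C[Si]1(C)C[C@@H]2[C@H](O1)CO[C@@H]2c2ccc(OC)c(OC)c2
A4 | alternative 2 | (3S)-3-[(bromomethyl)dimethylsilyloxy]-5-(3,4-dimethoxyphenyl)-2,3-dihydrofuran | BrC[Si](C)(C)O[C@@H]1COC(c2ccc(OC)c(OC)c2)=C1
A5 | alternative 3 | all-cis 4-benzoyloxy-2-(3,4-dimethoxyphenyl)tetrahydrofuran-3-carbaldehyde | O=C[C@@H]1[C@H](OC(=O)c2ccccc2)CO[C@@H]1c1ccc(OC)c(OC)c1
A6 | alternative 3 | C-(3,4-dimethoxyphenyl) D-arabinopyranoside with free 2-hydroxyl, equatorial 3-O-triflate and 4-O-benzoate (aryl equatorial) | O[C@H]1[C@H](OS(=O)(=O)C(F)(F)F)[C@H](OC(=O)c2ccccc2)CO[C@@H]1c3ccc(OC)c(OC)c3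
A7 | alternative 3 | D-arabinose | O=C[C@@H](O)[C@H](O)[C@H](O)CO
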